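**Retrosynthetic overview**
1. Endgame: HF unmasking of a C11=C12 silyl enol ether (sets C11), acetylation, and two reductions (C2, C9) of a ten-membered 8-hydroxy-2,9-dione.
2. Key disconnection: the ten-membered ring comes from an anionic retro-aldol ring expansion (C2–C8 cleavage) of a five/seven-fused hydroazulenol; the released enolate is hydroxylated at C8.
3. The seven-membered ring comes from ring-closing metathesis (C3=C4) after vinyl addition at C2 of a spiro-lactone cyclopentane-1,3-dione.
4. The spiro-γ-lactone with C6–Cl and C7–O comes from an aldol–lactonisation with an (S)-α-chloroaldehyde; C17–C19 come from reductive alkylation with pyruvate.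
5. Ring A and the cyclopentanedione come from one enantioselective Diels–Alder reaction. Ring order: ring A + cyclopentane, then lactone, then seven-membered ring, then ten-membered ring.

Assumption: atoms are located by the briarane numbers of the target (C1 quaternary ring-fusion carbon with CH3 = C15, C2 CHOAc, C3=C4, C5(=C16H2), C6 Cl, C7 lactone O, C8 OH, C9 OAc, C10 ring-fusion CH, C11 with CH3 = C20, C12 C=O, C13, C14 butanoate, C17 with CH3 = C18, C19 lactone C=O), and 4-methylcyclopent-4-ene-1,3-dione is taken as a catalogue compound.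

Step 1
Reactants: 1 pent-1-yn-3-one; 2 butanoic acid
Product: 3 (E)-3-oxopent-1-en-1-yl butanoate
Conditions: DABCO (10 mol %), CH2Cl2, 0 °C to 23 °C
Reagents that add atoms: none
Why: Amine-catalysed conjugate (oxa-Michael) addition of the carboxylic acid to the ynone gives the thermodynamically preferred E β-acyloxy enone, which already carries the C14 butanoate.

Step 2
Reactants: 3 (E)-3-oxopent-1-en-1-yl butanoate
Product: 4 (1E,3Z)-3-[(trimethylsilyl)oxy]penta-1,3-dien-1-yl butanoate
Conditions: Me3SiOTf, Et3N, Et2O, 0 °C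
Reagents that add atoms: trimethylsilyl trifluoromethanesulfonate, C[Si](C)(C)OS(=O)(=O)C(F)(F)F
Why: Soft enolisation and O-silylation of the ethyl ketone gives the Z silyl enol ether, a 1-acyloxy-3-silyloxy diene of the Danishefsky type.

Step 3
Reactants: 4 (1E,3Z)-3-[(trimethylsilyl)oxy]penta-1,3-dien-1-yl butanoate; 5 4-methylcyclopent-4-ene-1,3-dione
Product: 7 cis-fused bicyclic trione, via trimethylsilyl enol ether cycloadduct 6 (not isolated)
Conditions: (S)-o-tolyl-CBS-oxazaborolidine·HNTf2 (20 mol %), CH2Cl2, −78 °C; then aq. citric acid, THF, 0 °C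
Reagents that add atoms: none
Why: Catalytic enantioselective Diels–Alder reaction in which the nucleophilic diene terminus (C11) bonds to the unsubstituted alkene carbon (C10) and endo addition places the C14 butanoate cis to the dione ring and anti to the angular methyl, the chiral Lewis acid (its enantiomer would give the mirror series) fixing C1 and C14, after which mild acid hydrolyses only the trimethylsilyl enol ether.

Step 4
Reactants: 7 cis-fused bicyclic trione
Product: 9 C11=C12 tert-butyldimethylsilyl enol ether dione, via bis-silyl intermediate 8 (not isolated)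
Conditions: tBuMe2SiOTf (2.5 equiv), Et3N, CH2Cl2, 0 °C to 23 °C; pH 4 buffer work-up
Reagents that add atoms: tert-butyldimethylsilyl trifluoromethanesulfonate, CC(C)(C)[Si](C)(C)OS(=O)(=O)C(F)(F)F
Why: Equilibrating soft enolisation gives the tetrasubstituted silyl enol ether, which masks the C12 ketone, erases the C11 centre from the cycloaddition and cannot eliminate the C14 butanoate; the labile silyl vinylogous ester on the dione is hydrolysed on work-up.

Step 5
Reactants: 9 C11=C12 tert-butyldimethylsilyl enol ether dione; 10 methyl pyruvate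
Product: 12 methyl 2-(dion-8-yl)propanoate, via alkylidene dione 11 (not isolated)
Conditions: Hantzsch ester, L-proline (20 mol %), CH2Cl2, 23 °C
Reagents that add atoms: none
Why: Organocatalytic reductive Knoevenagel alkylation, in which the acidic dione condenses with the activated ketone of pyruvate and the alkylidene dione is reduced in the flask by hydride transfer; C8 and C17 are left uncontrolled because C8 later becomes planar and C17 is equilibrated in step 13.

Step 6
Reactants: 13 2-chlorobuta-1,3-diene; 14 oxirane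
Product: 16 3-methylidenepent-4-en-1-ol, via buta-1,3-dien-2-ylmagnesium chloride 15 (not isolated)
Conditions: Mg, ZnCl2 (2 mol %), THF, 45 °C; then oxirane, CuI (5 mol %), −30 °C to 0 °C; aq. NH4Cl
Reagents that add atoms: none
Why: Grignard formation from chloroprene followed by copper-catalysed epoxide opening gives the 2-substituted diene alcohol that carries C4 to C7 and C16.

Step 7
Reactants: 16 3-methylidenepent-4-en-1-ol
Product: 17 3-methylidenepent-4-enal
Conditions: Dess–Martin periodinane, CH2Cl2, 0 °C
Reagents that add atoms: none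
Why: Mild, non-basic alcohol oxidation gives the β,γ-unsaturated aldehyde without isomerisation into conjugation.

Step 8
Reactants: 17 3-methylidenepent-4-enal
Product: 18 (2S)-2-chloro-3-methylidenepent-4-enal
Conditions: N-chlorosuccinimide, (2R,5R)-2,5-diphenylpyrrolidine (10 mol %), CH2Cl2, −30 °C; used at once
Reagents that add atoms: N-chlorosuccinimide, O=C1CCC(=O)N1Cl
Why: Enamine-catalysed enantioselective α-chlorination, in which the C2-symmetric amine shields one enamine face and sets the S chloride that becomes C6.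

Step 9
Reactants: 12 methyl 2-(dion-8-yl)propanoate; 18 (2S)-2-chloro-3-methylidenepent-4-enal
Product: 20 spiro-γ-lactone dione, via aldol adduct 19 (not isolated)
Conditions: MgBr2·OEt2, Et3N, CH2Cl2, −20 °C to 0 °C
Reagents that add atoms: none
Why: Soft-enolisation aldol addition of the 2-substituted 1,3-dione to the α-chloroaldehyde under Cornforth–Felkin control gives the 6,7-anti chlorohydrin (C7 R) and is made irreversible by lactonisation of the magnesium aldolate onto the methyl ester; the C8 configuration is inconsequential.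

Step 10
Reactants: 20 spiro-γ-lactone dione
Product: 22 C2 vinyl carbinol, via lithium enolate 21 (not isolated)
Conditions: LiN(SiMe3)2 (1.05 equiv), THF, −78 °C; then CH2=CHMgBr, CeCl3, −78 °C to −40 °C; AcOH
Reagents that add atoms: vinylmagnesium bromide, C=C[Mg]Br
Why: The only enolisable ketone (C9, through H-10) is protected in the flask as its lithium enolate, which also blocks retro-aldol cleavage, so the organocerium 1,2-addition takes place at the non-enolisable C2 ketone rather than at the lactone or the butanoate; C10 is reprotonated from the convex face (cis fusion kept).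

Step 11
Reactants: 22 C2 vinyl carbinol
Product: 23 five/seven-fused hydroazulenol
Conditions: second-generation Grubbs catalyst (5 mol %), CH2Cl2 (2 mM), 40 °C
Reagents that add atoms: none
Why: Ring-closing metathesis between the two monosubstituted alkenes closes the seven-membered ring with a necessarily cis C3=C4 bond, while the less reactive 1,1-disubstituted C5 methylene stays exocyclic.

Step 12
Reactants: 23 five/seven-fused hydroazulenol
Product: 25 ten-membered 8-hydroxy-2,9-dione, via potassium enolate 24 (not isolated)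
Conditions: KN(SiMe3)2 (1.1 equiv), THF, −78 °C to −40 °C; then 2-(phenylsulfonyl)-3-phenyloxaziridine, −78 °C; AcOH
Reagents that add atoms: 2-(phenylsulfonyl)-3-phenyloxaziridine, O=S(=O)(c1ccccc1)N1OC1c1ccccc1
Why: Proposed new method: anionic retro-aldol ring expansion with enolate oxygenation in the same flask, in which the C2 potassium alkoxide cleaves the C2–C8 bond shared by the five- and seven-membered rings and merges them into the ten-membered (3Z)-dienone (driven by alkoxide-to-enolate conversion, relief of the congested tertiary aldolate and dienone conjugation; the endocyclic C7–O bond lies in the nodal plane of the enolate so β-elimination is slow), and the tetrasubstituted C8=C9 enolate, planar within the γ-lactone, is hydroxylated on the face anti to C6 to set C8; the closest known reactions are retro-aldol (De Mayo-type) fragmentative ring expansions and oxaziridine hydroxylation of enolates, which have not been combined on a hydroazulenol to give a cyclodecadienone.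

Step 13
Reactants: 25 ten-membered 8-hydroxy-2,9-dione
Product: 26 trans-fused 8-hydroxy-2,9-dione
Conditions: DBU (0.5 equiv), toluene, 40 °C
Reagents that add atoms: none
Why: Base-mediated epimerisation by enolisation and reprotonation α to the C9 ketone and α to the lactone carbonyl moves H-10 anti to C15 so that both ten-membered-ring bonds are equatorial on ring A (trans fusion) and places the C17 methyl anti to C9 (cis to the C8 hydroxyl), both taken as the thermodynamic arrangement.

Step 14
Reactants: 26 trans-fused 8-hydroxy-2,9-dione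
Product: 27 8,9-diol 2-ketone
Conditions: Zn(BH4)2, Et2O, −78 °C
Reagents that add atoms: none
Why: Chelation-controlled (Cram-chelate) reduction in which zinc bridges the C8 hydroxyl and the C9 carbonyl and hydride attacks the exposed face anti to C7, giving the required C9 alcohol, while the hindered cross-conjugated C2 ketone does not react at −78 °C.

Step 15
Reactants: 27 8,9-diol 2-ketone
Product: 28 2,8,9-triol
Conditions: (R)-2-methyl-CBS-oxazaborolidine (0.5 equiv), catecholborane, toluene, −78 °C
Reagents that add atoms: none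
Why: Corey–Bakshi–Shibata 1,2-reduction of the dienone, in which the oxazaborolidine distinguishes the tert-alkyl (C1) and alkenyl (C3) flanks and delivers hydride under reagent control to give the 2S allylic alcohol.

Step 16
Reactants: 28 2,8,9-triol
Product: 29 2,9-diacetate silyl enol ether
Conditions: Ac2O, pyridine, DMAP (10 mol %), CH2Cl2, 0 °C to 23 °C
Reagents that add atoms: acetic anhydride, CC(=O)OC(C)=O
Why: Nucleophile-catalysed acylation esterifies the two secondary alcohols and leaves the hindered tertiary C8 hydroxyl free.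

Step 17
Reactants: 29 2,9-diacetate silyl enol ether
Product: 30 CNP0283653.1
Conditions: HF·pyridine, pyridine, THF, −20 °C
Reagents that add atoms: none
Why: Protodesilylation of the silyl enol ether with kinetic protonation at C11 on the face anti to the axial C15 methyl gives the 11-methyl group cis to C15, and the buffered acidic medium neither enolises the new ketone nor eliminates the β-butanoate.

**Compound list**
1 | pent-1-yn-3-one | C#CC(=O)CC | starting material
2 | butanoic acid | CCCC(=O)O | starting material
3 | (E)-3-oxopent-1-en-1-yl butanoate | CCCC(=O)O/C=C/C(=O)CC | intermediate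
4 | (1E,3Z)-3-[(trimethylsilyl)oxy]penta-1,3-dien-1-yl butanoate | CCCC(=O)O/C=C/C(O[Si](C)(C)C)=C/C | intermediate
5 | 4-methylcyclopent-4-ene-1,3-dione | CC1=CC(=O)CC1=O | starting material
6 | Diels–Alder adduct as its C12 trimethylsilyl enol ether; cis-fused ring A/cyclopentane-1,3-dione, C14 butanoate cis to the dione ring | O=C1[C@]2(C)[C@@H]([C@H](C)C(O[Si](C)(C)C)=C[C@@H]2OC(=O)CCC)C(=O)C1 | intermediate
7 | cis-fused bicyclic trione: ring A with C12 ketone, C11 methyl cis to the butanoate, C14 butanoate; cyclopentane-1,3-dione C2(=O)–C8H2–C9(=O) fused at C1–C10 | O=C1[C@]2(C)[C@@H]([C@H](C)C(=O)C[C@@H]2OC(=O)CCC)C(=O)C1 | intermediate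
8 | bis(tert-butyldimethylsilyl) intermediate: C11=C12 enol ether plus O-silylated dione | O=C1[C@]2(C)[C@@H](C(C)=C(O[Si](C)(C)C(C)(C)C)C[C@@H]2OC(=O)CCC)C(O[Si](C)(C)C(C)(C)C)=C1 | intermediate
9 | cis-fused cyclopentane-1,3-dione with ring A as C11=C12 tert-butyldimethylsilyl enol ether and C14 butanoate | O=C1[C@]2(C)[C@@H](C(C)=C(O[Si](C)(C)C(C)(C)C)C[C@@H]2OC(=O)CCC)C(=O)C1 | intermediate
10 | methyl pyruvate (methyl 2-oxopropanoate) | CC(=O)C(=O)OC | starting material
11 | 8-alkylidene dione (Knoevenagel adduct of 9 and 10) | O=C1[C@]2(C)[C@@H](C(C)=C(O[Si](C)(C)C(C)(C)C)C[C@@H]2OC(=O)CCC)C(=O)C1=C(C)C(=O)OC | intermediate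
12 | methyl 2-(dion-8-yl)propanoate: dione 9 bearing CH(CH3)CO2CH3 at C8 (C8 enolisable, C17 epimer mixture) | O=C1[C@]2(C)[C@@H](C(C)=C(O[Si](C)(C)C(C)(C)C)C[C@@H]2OC(=O)CCC)C(=O)C1C(C)C(=O)OC | intermediate
13 | 2-chlorobuta-1,3-diene (chloroprene) | C=CC(Cl)=C | starting material
14 | oxirane | C1CO1 | starting material
15 | buta-1,3-dien-2-ylmagnesium chloride | C=CC(=C)[Mg]Cl | intermediate
16 | 3-methylidenepent-4-en-1-ol | C=CC(=C)CCO | intermediate
17 | 3-methylidenepent-4-enal | C=CC(=C)CC=O | intermediate
18 | (2S)-2-chloro-3-methylidenepent-4-enal | O=C[C@@H](Cl)C(=C)C=C | intermediate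
19 | aldol adduct: dione 12 bearing at C8 the (7R)-hydroxy-(6S)-chloro dienyl chain and the propanoate ester | O=C1[C@]2(C)[C@@H](C(C)=C(O[Si](C)(C)C(C)(C)C)C[C@@H]2OC(=O)CCC)C(=O)[C@]1(C(C)C(=O)OC)[C@@H](O)[C@@H](Cl)C(=C)C=C | intermediate
20 | spiro-γ-lactone dione: C8 spiro centre of lactone C8–C17H(CH3)–C19(=O)–O–C7H, C7 carrying (S)-CHCl–C(=CH2)–CH=CH2; C17 epimer mixture | O=C1[C@]2(C)[C@@H](C(C)=C(O[Si](C)(C)C(C)(C)C)C[C@@H]2OC(=O)CCC)C(=O)[C@@]13C(C)C(=O)O[C@H]3[C@@H](Cl)C(=C)C=C | intermediate
21 | lithium C9=C10 enolate of 20 | O=C1[C@]2(C)C(C(C)=C(O[Si](C)(C)C(C)(C)C)C[C@@H]2OC(=O)CCC)=C(O[Li])[C@@]13C(C)C(=O)O[C@H]3[C@@H](Cl)C(=C)C=C | intermediate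
22 | C2 vinyl carbinol: tertiary C2 alcohol bearing vinyl, C9 ketone, spiro-lactone and chain as in 20 (C2 and C8 configurations inconsequential) | C=C[C@]1(O)[C@]2(C)[C@@H](C(C)=C(O[Si](C)(C)C(C)(C)C)C[C@@H]2OC(=O)CCC)C(=O)[C@@]13C(C)C(=O)O[C@H]3[C@@H](Cl)C(=C)C=C | intermediate
23 | five/seven-fused hydroazulenol: seven-membered ring C2–C3=C4–C5(=CH2)–C6(Cl)–C7–C8 fused to the cyclopentanone at C2–C8, spiro-lactone at C8, tertiary C2 alcohol | C=C1C=C[C@]2(O)[C@]3(C)[C@@H](C(C)=C(O[Si](C)(C)C(C)(C)C)C[C@@H]3OC(=O)CCC)C(=O)[C@@]24C(C)C(=O)O[C@H]4[C@H]1Cl | intermediate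
24 | potassium C8=C9 enolate of the ring-expanded 2,9-dione | C=C1/C=C\C(=O)[C@]2(C)[C@@H](C(C)=C(O[Si](C)(C)C(C)(C)C)C[C@@H]2OC(=O)CCC)C(O[K])=C2C(C)C(=O)O[C@H]2[C@H]1Cl | intermediate
25 | ten-membered (3Z)-5-methylidene 2,9-dione with C8 hydroxyl, fused γ-lactone and C6 chloride; H-10 cis to C15, C17 epimer mixture | C=C1/C=C\C(=O)[C@]2(C)[C@@H](C(C)=C(O[Si](C)(C)C(C)(C)C)C[C@@H]2OC(=O)CCC)C(=O)[C@@]2(O)C(C)C(=O)O[C@H]2[C@H]1Cl | intermediate
26 | trans-fused 8-hydroxy-2,9-dione (H-10 anti to C15, C17 as in the target) | C=C1/C=C\C(=O)[C@]2(C)[C@H](C(C)=C(O[Si](C)(C)C(C)(C)C)C[C@@H]2OC(=O)CCC)C(=O)[C@@]2(O)[C@H](C)C(=O)O[C@H]2[C@H]1Cl | intermediate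
27 | 8,9-diol 2-ketone (C9 alcohol as in the target) | C=C1/C=C\C(=O)[C@]2(C)[C@H](C(C)=C(O[Si](C)(C)C(C)(C)C)C[C@@H]2OC(=O)CCC)[C@H](O)[C@@]2(O)[C@H](C)C(=O)O[C@H]2[C@H]1Cl | intermediate
28 | 2,8,9-triol (2S allylic alcohol) | C=C1/C=C\[C@H](O)[C@]2(C)[C@H](C(C)=C(O[Si](C)(C)C(C)(C)C)C[C@@H]2OC(=O)CCC)[C@H](O)[C@@]2(O)[C@H](C)C(=O)O[C@H]2[C@H]1Cl | intermediate
29 | 2,9-diacetate with ring A still as the C11=C12 tert-butyldimethylsilyl enol ether | C=C1/C=C\[C@H](OC(C)=O)[C@]2(C)[C@H](C(C)=C(O[Si](C)(C)C(C)(C)C)C[C@@H]2OC(=O)CCC)[C@H](OC(C)=O)[C@@]2(O)[C@H](C)C(=O)O[C@H]2[C@H]1Cl | intermediate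
30 | CNP0283653.1 | C=C1/C=C\[C@H](OC(C)=O)[C@]2(C)[C@H]([C@@H](C)C(=O)C[C@@H]2OC(=O)CCC)[C@H](OC(C)=O)[C@@]2(O)[C@H](C)C(=O)O[C@H]2[C@H]1Cl | target

**Totals**
Total step count: 17. Longest linear sequence: 14 (steps 1–5 and 9–17).

**Steps most likely to fail**

Step 9 (aldol–lactonisation of a weakly nucleophilic 1,3-dione with a labile α-chloroaldehyde). The fallback replaces the intermolecular aldol by an ester-tethered alkylation and sets out from 9. Reductive Knoevenagel alkylation with pyruvic acid in place of 10 gives the propanoic acid F1. Oxalyl chloride with catalytic DMF gives the acid chloride F2. ZnCl2-catalysed addition of F2 to aldehyde 18 gives the 1-chloroalkyl ester F3. Et3N in MeCN then closes the spiro-lactone by intramolecular C-alkylation of the dione, and the route is rejoined at 20.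

Step 10 (vinyl addition to a ketone flanked by two quaternary carbons, in the presence of a lactone and an ester). The fallback uses a smaller nucleophile followed by partial reduction and sets out from 20. The same enolate protection followed by ethynylmagnesium bromide and CeCl3 gives the ethynyl carbinol F4. Semihydrogenation (H2, Pd on CaCO3 poisoned with Pb(OAc)2, quinoline) then gives 22.

Step 12 (the proposed new ring expansion with enolate hydroxylation). The fallback uses known chemistry and closes the ten-membered ring by metathesis instead of by ring expansion; it sets out from 22, before the seven-membered ring is made. KN(SiMe3)2-induced retro-aldol opening of the cyclopentane and oxaziridine hydroxylation of the enolate give the ring-opened hydroxy diketone F5. Ring-closing metathesis of F5 (second-generation Grubbs catalyst, 0.5 mM, 40 °C) between the vinyl ketone and the diene terminus closes the ten-membered ring directly and comes back at 25.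

**Further compounds**
F1 | step 9 | 2-(dion-8-yl)propanoic acid (free acid analogue of 12) | O=C1[C@]2(C)[C@@H](C(C)=C(O[Si](C)(C)C(C)(C)C)C[C@@H]2OC(=O)CCC)C(=O)C1C(C)C(=O)O
F2 | step 9 | 2-(dion-8-yl)propanoyl chloride | O=C1[C@]2(C)[C@@H](C(C)=C(O[Si](C)(C)C(C)(C)C)C[C@@H]2OC(=O)CCC)C(=O)C1C(C)C(=O)Cl
F3 | step 9 | 1-chloroalkyl ester from F2 and 18 (1,2-dichloro-3-methylidenepent-4-enyl 2-(dion-8-yl)propanoate) | O=C1[C@]2(C)[C@@H](C(C)=C(O[Si](C)(C)C(C)(C)C)C[C@@H]2OC(=O)CCC)C(=O)C1C(C)C(=O)OC(Cl)[C@@H](Cl)C(=C)C=C
F4 | step 10 | C2 ethynyl carbinol (alkyne analogue of 22) | C#C[C@]1(O)[C@]2(C)[C@@H](C(C)=C(O[Si](C)(C)C(C)(C)C)C[C@@H]2OC(=O)CCC)C(=O)[C@@]13C(C)C(=O)O[C@H]3[C@@H](Cl)C(=C)C=C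
F5 | step 12 | ring-opened hydroxy diketone: ring A with a C1 propenoyl (C2 vinyl ketone) arm and a C10 acyl arm ending in the 8-hydroxy-γ-lactone with the chlorodiene chain | C=CC(=O)[C@]1(C)[C@@H](C(C)=C(O[Si](C)(C)C(C)(C)C)C[C@@H]1OC(=O)CCC)C(=O)[C@@]1(O)C(C)C(=O)O[C@H]1[C@@H](Cl)C(=C)C=C
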